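Assumption: labdane numbering and α/β face labels are used for all bicyclic compounds (C-11/C-12 are the two side-chain carbons of the tetranor compounds; the C-10 methyl is β). Reagents added in sequence to one flask count as one step.

**Overview (disconnections listed from the starting-material end)**
1. Rings A and B are never built: both, with C-5 and C-10 already set, come from (+)-sclareolide 1 → ester 2 → alcohol 3 → bromide 4 (the lactone C-8–O bond becomes the Δ8 olefin).
2. C-7–O comes from allylic oxidation (enone 5). C-6–O comes from hydroxylation of dienolate 6 (ketol 7), oxidation to dione 8, and hydride from the α face (6β-ketol 9).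
3. Key C–O step: 9 + acetaldehyde → hemiacetal 10 → 11. This 1,2-Tishchenko-type reduction makes the O-6 acetate and the 7α-OH (trans-diaxial) in one event.
4. Side chain: (Z)-iodide 14 is made from but-2-yn-1-ol 12 via alanate 13; reductive coupling of 11 with 14 forms C-12–C-13 and gives target 15.
5. No protecting groups and no ring-forming step.

**Route**

Step 1
Reactants: 1 (+)-sclareolide
Product: 2 methyl (5S,10S)-13,14,15,16-tetranorlabd-8-en-12-oate
Conditions: conc. H2SO4, MeOH, 65 °C
Reagents that add atoms: methanol, CO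
Why: Acid ionises the tertiary C-8–O lactone bond (E1 elimination with Fischer esterification) and, under equilibrating conditions, the most substituted Δ8(9) olefin results while C-5 and C-10 are untouched.

Step 2
Reactants: 2 methyl (5S,10S)-13,14,15,16-tetranorlabd-8-en-12-oate
Product: 3 (5S,10S)-13,14,15,16-tetranorlabd-8-en-12-ol
Conditions: LiAlH4, THF, 0 °C
Reagents that add atoms: none
Why: Hydride ester reduction gives the primary alcohol and leaves the unactivated tetrasubstituted olefin alone.

Step 3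
Reactants: 3 (5S,10S)-13,14,15,16-tetranorlabd-8-en-12-ol
Product: 4 (5S,10S)-12-bromo-13,14,15,16-tetranorlabd-8-ene
Conditions: CBr4, PPh3, CH2Cl2, 0 °C
Reagents that add atoms: carbon tetrabromide, BrC(Br)(Br)Br
Why: The Appel reaction converts the unhindered primary alcohol into the bromide by SN2 without touching the olefin.

Step 4
Reactants: 4 (5S,10S)-12-bromo-13,14,15,16-tetranorlabd-8-ene
Product: 5 (5S,10S)-12-bromo-13,14,15,16-tetranorlabd-8-en-7-one
Conditions: CrO3, 3,5-dimethylpyrazole, CH2Cl2, −20 °C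
Reagents that add atoms: chromium trioxide, O=[Cr](=O)=O
Why: Allylic oxidation by the CrO3–dimethylpyrazole complex takes the ring methylene C-7, the most accessible allylic CH2 of the Δ8 olefin (C-11 is shielded by the quaternary C-10 and the bromoethyl chain), and gives the conjugated enone.

Step 5
Reactants: 5 (5S,10S)-12-bromo-13,14,15,16-tetranorlabd-8-en-7-one
Product: 7 (5S,6R,10S)-12-bromo-6α-hydroxy-13,14,15,16-tetranorlabd-8-en-7-one, via potassium dienolate 6 (not isolated)
Conditions: KN(SiMe3)2, THF, −78 °C; then 2-(phenylsulfonyl)-3-phenyloxaziridine, −78 °C; AcOH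
Reagents that add atoms: 2-(phenylsulfonyl)-3-phenyloxaziridine, O=S(=O)(N1OC1c1ccccc1)c1ccccc1
Why: Kinetic α′-deprotonation at C-6 gives the cross-conjugated dienolate, and Davis enolate hydroxylation forms the C-6–O bond from the open α face (this C-6 configuration is erased in step 6 and need not be pure).

Step 6
Reactants: 7 (5S,6R,10S)-12-bromo-6α-hydroxy-13,14,15,16-tetranorlabd-8-en-7-one
Product: 8 (5S,10S)-12-bromo-13,14,15,16-tetranorlabd-8-ene-6,7-dione
Conditions: Dess–Martin periodinane, CH2Cl2, 0 °C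
Reagents that add atoms: none
Why: Dess–Martin oxidation turns the α-ketol into the ene-1,2-dione under neutral conditions that do not enolise C-5.

Step 7
Reactants: 8 (5S,10S)-12-bromo-13,14,15,16-tetranorlabd-8-ene-6,7-dione
Product: 9 (5S,6S,10S)-12-bromo-6β-hydroxy-13,14,15,16-tetranorlabd-8-en-7-one
Conditions: NaBH4 (0.3 equiv), CH2Cl2–MeOH, −78 °C
Reagents that add atoms: none
Why: In this chemoselective borohydride carbonyl reduction the non-conjugated C-6 carbonyl is more electrophilic than the enone carbonyl C-7, and hydride enters from the α face because the β face of C-6 lies under the syn-axial C-10 and 4β methyls, which sets the axial 6β-OH (6S).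

Step 8
Reactants: 9 (5S,6S,10S)-12-bromo-6β-hydroxy-13,14,15,16-tetranorlabd-8-en-7-one
Product: 11 (5S,6S,7S,10S)-12-bromo-7α-hydroxy-13,14,15,16-tetranorlabd-8-en-6β-yl acetate, via hemiacetal 10 (not isolated)
Conditions: CH3CHO (8 equiv), SmI2 (0.3 equiv, premixed with the aldehyde), THF, −10 °C
Reagents that add atoms: acetaldehyde, CC=O
Why: Proposed new method: a 1,2-variant of the Evans–Tishchenko reduction, in which the axial 6β-OH adds to acetaldehyde to give hemiacetal 10, its samarium alkoxide also binds O-7, and the hemiacetal C–H passes to C-7 on the β face (the only face the O-6 tether can reach) through a five-membered hydride-transfer array, so that one event turns the hemiacetal carbon into the O-6 acetate and sets 7α-OH (7S, trans-diaxial to O-6); the closest known reactions are the Evans–Tishchenko anti-reduction of β-hydroxy ketones (six-membered array) and the hydroxyl-directed triacetoxyborohydride reduction of α-ketols.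

Step 9
Reactants: 12 but-2-yn-1-ol
Product: 14 (Z)-3-iodobut-2-en-1-ol, via cyclic alkenylalanate 13 (not isolated)
Conditions: NaAlH2(OCH2CH2OCH3)2, THF, 0 to 23 °C; then I2, −78 °C
Reagents that add atoms: iodine, II
Why: Hydroxyl-directed trans-hydroalumination puts aluminium on C-3 cis to the CH2O group in a five-membered alanate, and iodinolysis with retention gives only the (Z)-iodide.

Step 10
Reactants: 11 (5S,6S,7S,10S)-12-bromo-7α-hydroxy-13,14,15,16-tetranorlabd-8-en-6β-yl acetate; 14 (Z)-3-iodobut-2-en-1-ol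
Product: 15 (5S,6S,7S,10S,13Z)-7α,15-dihydroxylabda-8,13-dien-6β-yl acetate
Conditions: NiBr2·CH3OCH2CH2OCH3 (10 mol %), 4,4′-di-tert-butyl-2,2′-bipyridine, Zn, NaI (0.25 equiv), N,N-dimethylacetamide, 25 °C
Reagents that add atoms: none
Why: In this nickel-catalysed reductive cross-electrophile coupling the alkenyl iodide adds to zerovalent nickel with retention of the Z geometry, the primary radical from the bromide is captured, and reductive elimination forms C-12–C-13 under conditions that leave the free hydroxyls and the hindered acetate untouched.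

**Compound list**
1 | (+)-sclareolide, (3aR,5aS,9aS,9bR)-3a,6,6,9a-tetramethyldecahydronaphtho[2,1-b]furan-2(1H)-one | C1C[C@@]3(C)OC(=O)C[C@@H]3[C@@]2(C)CCCC(C)(C)[C@H]12 | starting material
2 | methyl (5S,10S)-13,14,15,16-tetranorlabd-8-en-12-oate | C1CC(C)=C(CC(=O)OC)[C@@]2(C)CCCC(C)(C)[C@H]12 | intermediate
3 | (5S,10S)-13,14,15,16-tetranorlabd-8-en-12-ol | C1CC(C)=C(CCO)[C@@]2(C)CCCC(C)(C)[C@H]12 | intermediate
4 | (5S,10S)-12-bromo-13,14,15,16-tetranorlabd-8-ene | C1CC(C)=C(CCBr)[C@@]2(C)CCCC(C)(C)[C@H]12 | intermediate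
5 | (5S,10S)-12-bromo-13,14,15,16-tetranorlabd-8-en-7-one | C1C(=O)C(C)=C(CCBr)[C@@]2(C)CCCC(C)(C)[C@H]12 | intermediate
6 | potassium 6,8-dien-7-olate of 5 (formed in the flask) | C1=C([O-])C(C)=C(CCBr)[C@@]2(C)CCCC(C)(C)[C@H]12.[K+] | intermediate
7 | (5S,6R,10S)-12-bromo-6α-hydroxy-13,14,15,16-tetranorlabd-8-en-7-one | O[C@H]1C(=O)C(C)=C(CCBr)[C@@]2(C)CCCC(C)(C)[C@H]12 | intermediate
8 | (5S,10S)-12-bromo-13,14,15,16-tetranorlabd-8-ene-6,7-dione | O=C1C(=O)C(C)=C(CCBr)[C@@]2(C)CCCC(C)(C)[C@H]12 | intermediate
9 | (5S,6S,10S)-12-bromo-6β-hydroxy-13,14,15,16-tetranorlabd-8-en-7-one | O[C@@H]1C(=O)C(C)=C(CCBr)[C@@]2(C)CCCC(C)(C)[C@H]12 | intermediate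
10 | O-6 1-hydroxyethyl hemiacetal of 9 (samarium-bound in the flask; both epimers at the acetal carbon) | CC(O)O[C@@H]1C(=O)C(C)=C(CCBr)[C@@]2(C)CCCC(C)(C)[C@H]12 | intermediate
11 | (5S,6S,7S,10S)-12-bromo-7α-hydroxy-13,14,15,16-tetranorlabd-8-en-6β-yl acetate | CC(=O)O[C@@H]1[C@@H](O)C(C)=C(CCBr)[C@@]2(C)CCCC(C)(C)[C@H]12 | intermediate
12 | but-2-yn-1-ol | CC#CCO | starting material
13 | sodium 2,2-bis(2-methoxyethoxy)-3-methyl-2,5-dihydro-1,2-oxaaluminol-2-uide (cyclic alkenylalanate, formed in the flask) | CC1=CCO[Al-]1(OCCOC)OCCOC.[Na+] | intermediate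
14 | (Z)-3-iodobut-2-en-1-ol | OC/C=C(/C)I | intermediate
15 | (5S,6S,7S,10S,13Z)-7α,15-dihydroxylabda-8,13-dien-6β-yl acetate (CNP0183298.2) | CC(=O)O[C@@H]1[C@@H](O)C(C)=C(CC/C(C)=C\CO)[C@@]2(C)CCCC(C)(C)[C@H]12 | target

**Step count and risks**
Total step count: 10. Longest linear sequence: 9 (steps 1–8 and 10, from 1 to 15); step 9 is a one-step side branch.

The three steps most likely to fail:

Step 7. The hydride may partly attack C-7, or dione 8 may tautomerise toward C-5 before it is reduced. The fallback uses known chemistry, sets out from enone 5 and comes back at 11, replacing steps 5–8 by a singlet-oxygen route. Enone 5 is converted with KN(SiMe3)2 and N-phenylbis(trifluoromethanesulfonimide) into the dienyl triflate F1. Pd(OAc)2/PPh3/HCO2H/Bu3N reduces it to the 6,8-diene F2. O2, metal-free tetraphenylporphyrin and visible light add singlet oxygen across C-6/C-9 from the α face to give the endoperoxide F3. Et3N (Kornblum–DeLaMare rearrangement) opens it to the hydroxy enone F4. NaBH4/CeCl3·7H2O delivers hydride to C-6 from the α face to give the diol F5. Ac2O/DMAP acetylates only the secondary 6β-OH to give the hydroxy acetate F6. Catalytic Ph3SiOReO3 then moves the tertiary 9α-OH suprafacially to C-7 (1,3-allylic transposition), which gives 11.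

Step 8 (the new step). The five-membered hydride transfer may be slower than C-6 epimerisation of 9 by the trivalent samarium Lewis acid or than self-Tishchenko of acetaldehyde. The fallback uses known chemistry, sets out from 9 and comes back at 11. Hydroxyl-directed reduction with Me4NBH(OAc)3 (MeCN–AcOH, −20 °C) delivers hydride to C-7 from the β face and gives the trans-diol F7. Ac2O/DMAP/pyridine at 50 °C gives the diacetate F8. K2CO3 in MeOH at 0 °C cleaves only the less hindered allylic 7α-acetate (the 6β-acetate is shielded by the two syn-axial methyls), which gives 11.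

Step 10. Homocoupling or partial loss of the Z geometry at nickel may lower the yield. The fallback reverses the polarity, sets out from 14 and 11 and comes back at 15. Iodide 14 is silylated (t-BuMe2SiCl, imidazole) to the silyl ether F9. Treatment with (CH3)3CLi and then ZnBr2 at −78 °C gives, with retention, the alkenylzinc bromide F10 (3 equiv are used, one being spent on the free 7-OH of 11). Negishi coupling with bromide 11 under Pd2(dibenzylideneacetone)3/P(c-C5H9)3/N-methylimidazole gives the silyl-protected product F11. Bu4NF then gives 15.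

**Further compounds**
F1 | step 7 | dienyl triflate, (5S,10S)-12-bromo-13,14,15,16-tetranorlabda-6,8-dien-7-yl trifluoromethanesulfonate | C1=C(OS(=O)(=O)C(F)(F)F)C(C)=C(CCBr)[C@@]2(C)CCCC(C)(C)[C@H]12
F2 | step 7 | 6,8-diene, (5S,10S)-12-bromo-13,14,15,16-tetranorlabda-6,8-diene | C1=CC(C)=C(CCBr)[C@@]2(C)CCCC(C)(C)[C@H]12
F3 | step 7 | endoperoxide, 12-bromo-6α,9α-epidioxy-13,14,15,16-tetranorlabd-7-ene | [C@H]1(OO4)C=C(C)[C@]4(CCBr)[C@@]2(C)CCCC(C)(C)[C@H]12
F4 | step 7 | hydroxy enone, 12-bromo-9α-hydroxy-13,14,15,16-tetranorlabd-7-en-6-one | O=C1C=C(C)[C@](O)(CCBr)[C@@]2(C)CCCC(C)(C)[C@H]12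
F5 | step 7 | diol, 12-bromo-13,14,15,16-tetranorlabd-7-ene-6β,9α-diol | O[C@@H]1C=C(C)[C@](O)(CCBr)[C@@]2(C)CCCC(C)(C)[C@H]12
F6 | step 7 | hydroxy acetate, 12-bromo-9α-hydroxy-13,14,15,16-tetranorlabd-7-en-6β-yl acetate | CC(=O)O[C@@H]1C=C(C)[C@](O)(CCBr)[C@@]2(C)CCCC(C)(C)[C@H]12
F7 | step 8 | trans-diol, 12-bromo-13,14,15,16-tetranorlabd-8-ene-6β,7α-diol | O[C@@H]1[C@@H](O)C(C)=C(CCBr)[C@@]2(C)CCCC(C)(C)[C@H]12
F8 | step 8 | diacetate, 12-bromo-13,14,15,16-tetranorlabd-8-ene-6β,7α-diyl diacetate | CC(=O)O[C@@H]1[C@@H](OC(C)=O)C(C)=C(CCBr)[C@@]2(C)CCCC(C)(C)[C@H]12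
F9 | step 10 | silyl ether, (Z)-tert-butyl[(3-iodobut-2-en-1-yl)oxy]dimethylsilane | CC(C)(C)[Si](C)(C)OC/C=C(/C)I
F10 | step 10 | alkenylzinc bromide, (Z)-[4-(tert-butyldimethylsilyloxy)but-2-en-2-yl]zinc bromide | CC(C)(C)[Si](C)(C)OC/C=C(/C)[Zn]Br
F11 | step 10 | silyl-protected product, (13Z)-15-(tert-butyldimethylsilyloxy)-7α-hydroxylabda-8,13-dien-6β-yl acetate | CC(=O)O[C@@H]1[C@@H](O)C(C)=C(CC/C(C)=C\CO[Si](C)(C)C(C)(C)C)[C@@]2(C)CCCC(C)(C)[C@H]12
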